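**Plan**
1. Retrosynthetic cuts, in order: the C8 and C9 ester C–O bonds; the C7–C11 bond (isopropenyl, by epoxide opening); the C1–C10 bond of ring A (oxidative coupling of two enol ethers); the C1 methylene and C3 of the side chain; the C4–C5 bond (Ireland–Claisen), back to 3-methylcyclohex-2-en-1-one.
2. Enabling feature: the C2 ketone of ring A and the oxygen-bearing C9 of ring B are 1,4-related through the ring-fusion bond C1–C10, so ring A can be closed by joining the α-carbons C1 and C10 of two enol ethers under oxidation.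
3. Forward order: ring B is the starting cyclohexenone; the C4 side chain is attached to C5, homologated and turned into a 2-methoxyallyl group; ring B becomes a 2-silyloxydiene; anodic coupling closes ring A as a cis-decalin; ring B is then functionalised at C9, C8 and C7 and esterified.
4. Stereochemistry: C5 from a CBS reduction relayed by the suprafacial [3,3] shift; C4 from enolate geometry in a chair transition state; C10 (cis fusion) from the tether on C5; C9 from β-face hydride delivery; C8 from hydroxyl-directed epoxidation; C7 from anti opening of the epoxide.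

Key step: step 11

Remark: eremophilane numbering is used (ring A = C1–C5 and C10, ring B = C5–C10, C11 = isopropenyl carbon on C7), β is the face of the C5 methyl group, and the target is read as the 8α-acetate 9α-(E)-2-methylbut-2-enoate with (4S,5R,7R,8R,9S,10S) configuration.

**Step 1**
Reactants: 1 3-methylcyclohex-2-en-1-one
Product: 2 (1R)-3-methylcyclohex-2-en-1-ol
Conditions: (S)-1-methyl-3,3-diphenyltetrahydro-1H,3H-pyrrolo[1,2-c][1,3,2]oxazaborole (10 mol %), BH3·SMe2, THF, −20 °C; MeOH
Reagents that add atoms: none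
Why: Corey–Bakshi–Shibata reduction in which the alkenyl side of the enone takes the role of the large group, so that the (S)-oxazaborolidine should deliver hydride to the face that gives the (R)-allylic alcohol, the source of absolute configuration for C5.

**Step 2**
Reactants: 2 (1R)-3-methylcyclohex-2-en-1-ol; 3 propanoyl chloride
Product: 4 (1R)-3-methylcyclohex-2-en-1-yl propanoate
Conditions: pyridine, 4-(dimethylamino)pyridine (DMAP, 5 mol %), CH2Cl2, 0 °C
Reagents that add atoms: none
Why: Routine DMAP-catalysed acylation of a secondary allylic alcohol by an acid chloride under basic conditions that avoid ionisation of the allylic C–O bond.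

**Step 3**
Reactants: 4 (1R)-3-methylcyclohex-2-en-1-yl propanoate
Product: 7 (2R)-2-[(1S)-1-methylcyclohex-2-en-1-yl]propanoic acid, via trimethylsilyl ketene acetal 5 (not isolated), via trimethylsilyl ester 6 (not isolated)
Conditions: LiN(CHMe2)2, THF, −78 °C; Me3SiCl, Et3N; −78 → 60 °C; 1 M HCl
Reagents that add atoms: none
Why: Ireland–Claisen rearrangement: deprotonation in THF without polar additive gives the (E)-silyl ketene acetal (methyl cis to the allylic oxygen), and its suprafacial [3,3] shift through a chair-like transition state moves the C–O chirality to the quaternary C5 and sets C4 relative to it.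

**Step 4**
Reactants: 7 (2R)-2-[(1S)-1-methylcyclohex-2-en-1-yl]propanoic acid
Product: 9 (3R)-1-diazo-3-[(1S)-1-methylcyclohex-2-en-1-yl]butan-2-one, via acid chloride 8 (not isolated)
Conditions: (COCl)2, HCONMe2 (catalytic), CH2Cl2, 0 °C → rt; CH2N2 (excess), Et2O, 0 °C
Reagents that add atoms: diazomethane, C=[N+]=[N-]
Why: First half of the Arndt–Eistert homologation (acid chloride, then acylation of diazomethane), run without amine base so that C4 is not epimerised through a ketene.

**Step 5**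
Reactants: 9 (3R)-1-diazo-3-[(1S)-1-methylcyclohex-2-en-1-yl]butan-2-one
Product: 11 methyl (3S)-3-[(1R)-1-methylcyclohex-2-en-1-yl]butanoate, via ketene 10 (not isolated)
Conditions: AgO2CPh (10 mol %), Et3N, MeOH, rt, dark
Reagents that add atoms: methanol, CO
Why: Silver-catalysed Wolff rearrangement, in which C4 migrates with retention to a ketene that methanol captures as the homologated methyl ester.

**Step 6**
Reactants: 11 methyl (3S)-3-[(1R)-1-methylcyclohex-2-en-1-yl]butanoate
Product: 13 methyl (3S)-3-[(1S,3RS)-3-hydroxy-1-methylcyclohexyl]butanoate, via 9-borabicyclononyl adduct 12 (not isolated)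
Conditions: 9-borabicyclo[3.3.1]nonane, THF, 65 °C; 30% H2O2, aq NaOAc, 0 °C → rt
Reagents that add atoms: hydrogen peroxide, OO
Why: Hydroboration–oxidation with a bulky dialkylborane that should place boron on C9, the alkene carbon remote from the quaternary C5, and that leaves the ester alone; the carbinol centre formed is removed in step 7.

**Step 7**
Reactants: 13 methyl (3S)-3-[(1S,3RS)-3-hydroxy-1-methylcyclohexyl]butanoate
Product: 14 methyl (3S)-3-[(1S)-1-methyl-3-oxocyclohexyl]butanoate
Conditions: n-Pr4NRuO4 (5 mol %), N-methylmorpholine N-oxide, 4 Å molecular sieves, CH2Cl2, rt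
Reagents that add atoms: none
Why: Ley–Griffith oxidation of the secondary alcohol to the C9 ketone under neutral conditions.

**Step 8**
Reactants: 14 methyl (3S)-3-[(1S)-1-methyl-3-oxocyclohexyl]butanoate
Product: 15 methyl (3S)-3-[(1S)-1-methyl-5-oxocyclohex-3-en-1-yl]butanoate
Conditions: 2-iodoxybenzoic acid (IBX), DMSO–toluene, 70 °C
Reagents that add atoms: none
Why: IBX dehydrogenation of a ketone to the enone, which can only run toward C8–C7 because the other α-carbon (C10) has the fully substituted C5 as its neighbour.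

**Step 9**
Reactants: 15 methyl (3S)-3-[(1S)-1-methyl-5-oxocyclohex-3-en-1-yl]butanoate
Product: 16 methyl (3S)-3-[(1R)-3-{[tert-butyl(dimethyl)silyl]oxy}-1-methylcyclohexa-2,4-dien-1-yl]butanoate
Conditions: t-BuMe2SiOSO2CF3, Et3N, CH2Cl2, −78 → 0 °C
Reagents that add atoms: tert-butyldimethylsilyl trifluoromethanesulfonate, CC(C)(C)[Si](C)(C)OS(=O)(=O)C(F)(F)F
Why: Silyl triflate–amine enolisation of a cyclohexenone, which takes the α'-proton (C10) and gives the cross-conjugated 2-silyloxydiene while the less acidic ester stays untouched at low temperature.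

**Step 10**
Reactants: 16 methyl (3S)-3-[(1R)-3-{[tert-butyl(dimethyl)silyl]oxy}-1-methylcyclohexa-2,4-dien-1-yl]butanoate
Product: 17 tert-butyl({(3R)-3-[(2S)-4-methoxypent-4-en-2-yl]-3-methylcyclohexa-1,5-dien-1-yl}oxy)dimethylsilane
Conditions: Cp2TiMe2, toluene, 70 °C, dark; filtration through basic alumina
Reagents that add atoms: dimethyltitanocene, C[Ti](C)(C1C=CC=C1)C1C=CC=C1
Why: Petasis methylenation of the ester carbonyl to the methyl enol ether (2-methoxyallyl group), chemoselective at this stage because the ketone is stored as its silyl dienol ether, which the titanium methylidene does not attack.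

**Step 11**
Reactants: 17 tert-butyl({(3R)-3-[(2S)-4-methoxypent-4-en-2-yl]-3-methylcyclohexa-1,5-dien-1-yl}oxy)dimethylsilane
Product: 18 (4aR,5S,8aS)-7,7-dimethoxy-4a,5-dimethyl-4a,5,6,7,8,8a-hexahydronaphthalen-1(4H)-one
Conditions: undivided cell, reticulated vitreous carbon anode, Pt cathode, constant current, 0.1 M LiClO4, 2,6-lutidine, MeOH–THF (1:4), rt, 2.2 F/mol
Reagents that add atoms: methanol, CO
Why: Intramolecular anodic olefin coupling, the electrochemical relative of the oxidative cross-coupling of a silyl enol ether with an alkyl enol ether to a 1,4-dicarbonyl monoketal: the silyloxydiene is the more easily oxidised π system and gives a radical cation with its highest coefficient at C10, which the nucleophilic CH2 terminus (C1) of the methoxyalkene attacks. Ring A closes in a six-membered mode that is exo to the C9=C10 bond and endo to the C1=C2 bond, whereas bonding to the other diene terminus C7 would need a seven-membered ring. Methanol traps the C2 oxocarbenium ion as the dimethyl ketal, and the C9 allyl radical loses a second electron and then its silyl group to methanol, which restores the C7=C8–C9 enone. The new stereocentre C10 is controlled by C5, because the chain on C5 can reach C10 only in an axial trajectory on its own face, anti to the C5 methyl group, so that the ring fusion is cis (10β-H). The step needs oxidation at the dienol ether before the methoxyalkene and ring closure before solvent capture, which the lower oxidation potential of the diene and the short tether should secure, while 2,6-lutidine keeps the medium from turning acidic.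

**Step 12**
Reactants: 18 (4aR,5S,8aS)-7,7-dimethoxy-4a,5-dimethyl-4a,5,6,7,8,8a-hexahydronaphthalen-1(4H)-one
Product: 19 (1R,4aR,5S,8aS)-7,7-dimethoxy-4a,5-dimethyl-1,4,4a,5,6,7,8,8a-octahydronaphthalen-1-ol (9α-alcohol)
Conditions: NaBH4, CeCl3·7H2O, MeOH, −78 °C
Reagents that add atoms: none
Why: Luche 1,2-reduction, in which hydride should reach C9 from the β-face because ring A (C4 axial on ring B) screens the α-face, giving the 9α-alcohol.

**Step 13**
Reactants: 19 (1R,4aR,5S,8aS)-7,7-dimethoxy-4a,5-dimethyl-1,4,4a,5,6,7,8,8a-octahydronaphthalen-1-ol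
Product: 20 (1S,2S,3R,4aR,5S,8aS)-2,3-epoxy-7,7-dimethoxy-4a,5-dimethyldecahydronaphthalen-1-ol (7α,8α-epoxide, 9α-alcohol)
Conditions: VO(acac)2 (5 mol %), t-BuOOH, CH2Cl2, 0 °C → rt
Reagents that add atoms: tert-butyl hydroperoxide, CC(C)(C)OO
Why: Vanadium-catalysed hydroxyl-directed epoxidation of an allylic alcohol, which delivers oxygen syn to the 9α-hydroxyl group and so places the epoxide on the α-face of C7–C8, the face that an undirected reagent would avoid.

**Step 14**
Reactants: 20 (1S,2S,3R,4aR,5S,8aS)-2,3-epoxy-7,7-dimethoxy-4a,5-dimethyldecahydronaphthalen-1-ol; 21 2-bromopropene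
Product: 23 (1S,2R,3R,4aR,5S,8aS)-7,7-dimethoxy-4a,5-dimethyl-3-(prop-1-en-2-yl)decahydronaphthalene-1,2-diol, via isopropenylmagnesium bromide 22 (not isolated)
Conditions: 21, Mg, THF, rt; then 20, CuBr·SMe2 (15 mol %), THF, −30 → 0 °C; aq NH4Cl
Reagents that add atoms: none
Why: Copper-catalysed Grignard opening of an epoxide by SN2 attack anti to the oxygen, expected at C7 because C8 is deactivated and shielded by the neighbouring C9 alkoxide (the usual distal opening of cis-2,3-epoxycyclohexanols), which sets the 7β-isopropenyl group and leaves the 8α,9α-diol.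

**Step 15**
Reactants: 23 (1S,2R,3R,4aR,5S,8aS)-7,7-dimethoxy-4a,5-dimethyl-3-(prop-1-en-2-yl)decahydronaphthalene-1,2-diol
Product: 24 (1S,2R,3R,4aR,5S,8aS)-2-{[tert-butyl(dimethyl)silyl]oxy}-7,7-dimethoxy-4a,5-dimethyl-3-(prop-1-en-2-yl)decahydronaphthalen-1-ol
Conditions: t-BuMe2SiCl, imidazole, HCONMe2, 0 °C
Reagents that add atoms: tert-butyldimethylsilyl chloride, CC(C)(C)[Si](C)(C)Cl
Why: Selective silylation of the less hindered, equatorial 8-hydroxyl group of a diol, the axial 9-hydroxyl group being flanked by the ring fusion and syn-axial to C4.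

**Step 16**
Reactants: 24 (1S,2R,3R,4aR,5S,8aS)-2-{[tert-butyl(dimethyl)silyl]oxy}-7,7-dimethoxy-4a,5-dimethyl-3-(prop-1-en-2-yl)decahydronaphthalen-1-ol; 25 (2E)-2-methylbut-2-enoyl chloride (tigloyl chloride)
Product: 26 (1S,2R,3R,4aR,5S,8aS)-2-{[tert-butyl(dimethyl)silyl]oxy}-7,7-dimethoxy-4a,5-dimethyl-3-(prop-1-en-2-yl)decahydronaphthalen-1-yl (2E)-2-methylbut-2-enoate
Conditions: pyridine, DMAP, toluene, 80 °C
Reagents that add atoms: none
Why: DMAP-catalysed acylation of the hindered axial alcohol by the acid chloride at raised temperature, done while O8 carries a silyl group so that no acyl migration can confuse the two esters.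

**Step 17**
Reactants: 26 (1S,2R,3R,4aR,5S,8aS)-2-{[tert-butyl(dimethyl)silyl]oxy}-7,7-dimethoxy-4a,5-dimethyl-3-(prop-1-en-2-yl)decahydronaphthalen-1-yl (2E)-2-methylbut-2-enoate
Product: 27 (1S,2R,3R,4aR,5S,8aS)-2-hydroxy-4a,5-dimethyl-7-oxo-3-(prop-1-en-2-yl)decahydronaphthalen-1-yl (2E)-2-methylbut-2-enoate
Conditions: 48% aq HF, MeCN, 0 °C → rt
Reagents that add atoms: water, O
Why: Acid-mediated desilylation together with hydrolysis of the dimethyl ketal, acid being chosen over fluoride ion so that the tigloyl group does not move to the freed 8-hydroxyl group.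

**Step 18**
Reactants: 27 (1S,2R,3R,4aR,5S,8aS)-2-hydroxy-4a,5-dimethyl-7-oxo-3-(prop-1-en-2-yl)decahydronaphthalen-1-yl (2E)-2-methylbut-2-enoate
Product: 28 (1S,2R,3R,4aR,5S,8aS)-2-acetoxy-4a,5-dimethyl-7-oxo-3-(prop-1-en-2-yl)decahydronaphthalen-1-yl (2E)-2-methylbut-2-enoate (CNP0204573.1)
Conditions: Ac2O, pyridine, DMAP (catalytic), CH2Cl2, rt
Reagents that add atoms: acetic anhydride, CC(=O)OC(C)=O
Why: DMAP-catalysed acetylation of the equatorial secondary alcohol, which completes the target.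

**Compound list**
1 | 3-methylcyclohex-2-en-1-one | CC1=CC(=O)CCC1 | starting material
2 | (1R)-3-methylcyclohex-2-en-1-ol | CC1=C[C@H](O)CCC1 | intermediate
3 | propanoyl chloride | CCC(=O)Cl | starting material
4 | (1R)-3-methylcyclohex-2-en-1-yl propanoate | CCC(=O)O[C@H]1C=C(C)CCC1 | intermediate
5 | trimethyl{[(1E)-1-{[(1R)-3-methylcyclohex-2-en-1-yl]oxy}prop-1-en-1-yl]oxy}silane | C/C=C(/O[Si](C)(C)C)O[C@H]1C=C(C)CCC1 | intermediate
6 | trimethylsilyl (2R)-2-[(1S)-1-methylcyclohex-2-en-1-yl]propanoate | C[C@@H](C(=O)O[Si](C)(C)C)[C@]1(C)C=CCCC1 | intermediate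
7 | (2R)-2-[(1S)-1-methylcyclohex-2-en-1-yl]propanoic acid | C[C@@H](C(=O)O)[C@]1(C)C=CCCC1 | intermediate
8 | (2R)-2-[(1S)-1-methylcyclohex-2-en-1-yl]propanoyl chloride | C[C@@H](C(Cl)=O)[C@]1(C)C=CCCC1 | intermediate
9 | (3R)-1-diazo-3-[(1S)-1-methylcyclohex-2-en-1-yl]butan-2-one | C[C@@H](C(=O)C=[N+]=[N-])[C@]1(C)C=CCCC1 | intermediate
10 | (3S)-3-[(1S)-1-methylcyclohex-2-en-1-yl]but-1-en-1-one (ketene) | C[C@@H](C=C=O)[C@]1(C)C=CCCC1 | intermediate
11 | methyl (3S)-3-[(1R)-1-methylcyclohex-2-en-1-yl]butanoate | C[C@@H](CC(=O)OC)[C@]1(C)C=CCCC1 | intermediate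
12 | methyl (3S)-3-[(1S)-3-(9-borabicyclo[3.3.1]nonan-9-yl)-1-methylcyclohexyl]butanoate (both ring C3 epimers) | C[C@@H](CC(=O)OC)[C@]1(C)CC(B2C3CCCC2CCC3)CCC1 | intermediate
13 | methyl (3S)-3-[(1S,3RS)-3-hydroxy-1-methylcyclohexyl]butanoate | C[C@@H](CC(=O)OC)[C@]1(C)CC(O)CCC1 | intermediate
14 | methyl (3S)-3-[(1S)-1-methyl-3-oxocyclohexyl]butanoate | C[C@@H](CC(=O)OC)[C@]1(C)CC(=O)CCC1 | intermediate
15 | methyl (3S)-3-[(1S)-1-methyl-5-oxocyclohex-3-en-1-yl]butanoate | C[C@@H](CC(=O)OC)[C@]1(C)CC(=O)C=CC1 | intermediate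
16 | methyl (3S)-3-[(1R)-3-{[tert-butyl(dimethyl)silyl]oxy}-1-methylcyclohexa-2,4-dien-1-yl]butanoate | C[C@@H](CC(=O)OC)[C@]1(C)C=C(O[Si](C)(C)C(C)(C)C)C=CC1 | intermediate
17 | tert-butyl({(3R)-3-[(2S)-4-methoxypent-4-en-2-yl]-3-methylcyclohexa-1,5-dien-1-yl}oxy)dimethylsilane | C[C@@H](CC(OC)=C)[C@]1(C)C=C(O[Si](C)(C)C(C)(C)C)C=CC1 | intermediate
18 | (4aR,5S,8aS)-7,7-dimethoxy-4a,5-dimethyl-4a,5,6,7,8,8a-hexahydronaphthalen-1(4H)-one | O=C1C=CC[C@@]2(C)[C@@H]1CC(OC)(OC)C[C@@H]2C | intermediate
19 | (1R,4aR,5S,8aS)-7,7-dimethoxy-4a,5-dimethyl-1,4,4a,5,6,7,8,8a-octahydronaphthalen-1-ol | O[C@@H]1C=CC[C@@]2(C)[C@@H]1CC(OC)(OC)C[C@@H]2C | intermediate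
20 | (1S,2S,3R,4aR,5S,8aS)-2,3-epoxy-7,7-dimethoxy-4a,5-dimethyldecahydronaphthalen-1-ol | O[C@@H]1[C@@H]3O[C@@H]3C[C@@]2(C)[C@@H]1CC(OC)(OC)C[C@@H]2C | intermediate
21 | 2-bromopropene | CC(Br)=C | starting material
22 | isopropenylmagnesium bromide | CC(=C)[Mg]Br | intermediate
23 | (1S,2R,3R,4aR,5S,8aS)-7,7-dimethoxy-4a,5-dimethyl-3-(prop-1-en-2-yl)decahydronaphthalene-1,2-diol | C=C(C)[C@H]1C[C@@]2(C)[C@H](CC(OC)(OC)C[C@@H]2C)[C@H](O)[C@@H]1O | intermediate
24 | (1S,2R,3R,4aR,5S,8aS)-2-{[tert-butyl(dimethyl)silyl]oxy}-7,7-dimethoxy-4a,5-dimethyl-3-(prop-1-en-2-yl)decahydronaphthalen-1-ol | C=C(C)[C@H]1C[C@@]2(C)[C@H](CC(OC)(OC)C[C@@H]2C)[C@H](O)[C@@H]1O[Si](C)(C)C(C)(C)C | intermediate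
25 | (2E)-2-methylbut-2-enoyl chloride | C/C=C(/C(=O)Cl)C | starting material
26 | (1S,2R,3R,4aR,5S,8aS)-2-{[tert-butyl(dimethyl)silyl]oxy}-7,7-dimethoxy-4a,5-dimethyl-3-(prop-1-en-2-yl)decahydronaphthalen-1-yl (2E)-2-methylbut-2-enoate | C=C(C)[C@H]1C[C@@]2(C)[C@H](CC(OC)(OC)C[C@@H]2C)[C@H](OC(=O)/C(C)=C/C)[C@@H]1O[Si](C)(C)C(C)(C)C | intermediate
27 | (1S,2R,3R,4aR,5S,8aS)-2-hydroxy-4a,5-dimethyl-7-oxo-3-(prop-1-en-2-yl)decahydronaphthalen-1-yl (2E)-2-methylbut-2-enoate | C=C(C)[C@H]1C[C@@]2(C)[C@H](CC(=O)C[C@@H]2C)[C@H](OC(=O)/C(C)=C/C)[C@@H]1O | intermediate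
28 | (1S,2R,3R,4aR,5S,8aS)-2-acetoxy-4a,5-dimethyl-7-oxo-3-(prop-1-en-2-yl)decahydronaphthalen-1-yl (2E)-2-methylbut-2-enoate | C=C(C)[C@H]1C[C@@]2(C)[C@H](CC(=O)C[C@@H]2C)[C@H](OC(=O)/C(C)=C/C)[C@@H]1OC(C)=O | target

**Step count and risks**
Total: 18 steps. Longest linear sequence: 18 steps from 1 (reagent 22 is made in the flask within step 14).

Steps most likely to fail:

1. Step 11. The diene radical cation may be captured by methanol, or oxidised further, before the C1–C10 bond forms; bonding at C7 is a lesser risk. The fallback sets out from 17 and returns at 18, and replaces anodic radical-cation chemistry with chemical oxidation of a dienolate. Dilute HCl in THF hydrolyses both enol ethers to (4S)-4-[(1S)-1-methyl-5-oxocyclohex-3-en-1-yl]pentan-2-one F1. Double kinetic deprotonation (LiN(CHMe2)2, 2.2 equivalents, THF, −78 °C, at the methyl group C1 and at C10) followed by CuCl2 in HCONMe2 (oxidative enolate coupling) should give the cis-fused (4aR,5S,8aS)-4a,5-dimethyl-4a,5,8,8a-tetrahydronaphthalene-1,7(4H,6H)-dione F2. The saturated C2 ketone is then ketalised in preference to the enone (HC(OMe)3, MeOH, pyridinium p-toluenesulfonate) to give 18.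

2. Step 14. The organocopper reagent may attack C8 instead of C7, or open the epoxide only slowly next to the C5 methyl group, so that halohydrin formation by magnesium bromide takes over. The fallback sets out from 18 and returns at 23; it forms the C7–C11 bond by 1,4-addition, where regiochemistry is fixed by the enone, and brings in the C8 oxygen by enol ether oxidation and inversion. Copper-catalysed conjugate addition of 22 in the presence of Me3SiCl (CuBr·SMe2, THF, −78 °C), expected on the open β-face, gives the 7β-isopropenyl trimethylsilyl enol ether F3. Rubottom oxidation (m-chloroperbenzoic acid, NaHCO3, CH2Cl2, −20 °C, then mild desilylation), expected on the same convex face, gives the 8β-hydroxy 9-ketone F4. A Mitsunobu reaction (4-nitrobenzoic acid, PPh3, diisopropyl azodicarboxylate) inverts C8 to the 8α-(4-nitrobenzoyloxy) 9-ketone F5. NaBH4 (MeOH, −40 °C), adding from the β-face, gives the 8α-(4-nitrobenzoyloxy)-9α-alcohol F6, and K2CO3 in MeOH removes the ester to return diol 23.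

3. Step 3. The C4 configuration may be eroded by a competing boat-like transition state or by incomplete control of enolate geometry. The fallback sets out from 2 and returns at 7; it leaves only C5 to the sigmatropic shift and sets C4 by auxiliary-controlled alkylation. Acetylation (Ac2O, pyridine) gives (1R)-3-methylcyclohex-2-en-1-yl acetate F7. Its Ireland–Claisen rearrangement (LiN(CHMe2)2, Me3SiCl, THF, −78 → 60 °C) runs through the silyl ketene acetal F8 and the trimethylsilyl ester F9 to [(1R)-1-methylcyclohex-2-en-1-yl]acetic acid F10. Pivaloyl chloride and Et3N give the mixed pivalic anhydride F11, which acylates lithiated (4R)-4-benzyl-1,3-oxazolidin-2-one to the imide F12. Methylation of its sodium enolate (NaN(SiMe3)2, CH3I, THF, −78 °C) on the face away from the benzyl group gives the (2R)-propanoyl imide F13, and LiOH with H2O2 removes the auxiliary to return acid 7.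

**Further compounds**
F1 | step 11 | (4S)-4-[(1S)-1-methyl-5-oxocyclohex-3-en-1-yl]pentan-2-one | C[C@@H](CC(C)=O)[C@]1(C)CC(=O)C=CC1
F2 | step 11 | (4aR,5S,8aS)-4a,5-dimethyl-4a,5,8,8a-tetrahydronaphthalene-1,7(4H,6H)-dione | O=C1C=CC[C@@]2(C)[C@@H]1CC(=O)C[C@@H]2C
F3 | step 14 | 7β-isopropenyl trimethylsilyl enol ether (C8=C9, 9-OSiMe3) from 18 | C=C(C)[C@H]1C[C@@]2(C)[C@H](CC(OC)(OC)C[C@@H]2C)C(O[Si](C)(C)C)=C1
F4 | step 14 | 8β-hydroxy-7β-isopropenyl 9-ketone (C2 dimethyl ketal) | C=C(C)[C@H]1C[C@@]2(C)[C@H](CC(OC)(OC)C[C@@H]2C)C(=O)[C@H]1O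
F5 | step 14 | 8α-(4-nitrobenzoyloxy)-7β-isopropenyl 9-ketone (C2 dimethyl ketal) | C=C(C)[C@H]1C[C@@]2(C)[C@H](CC(OC)(OC)C[C@@H]2C)C(=O)[C@@H]1OC(=O)c1ccc(cc1)[N+](=O)[O-]
F6 | step 14 | 8α-(4-nitrobenzoyloxy)-7β-isopropenyl-9α-alcohol (C2 dimethyl ketal) | C=C(C)[C@H]1C[C@@]2(C)[C@H](CC(OC)(OC)C[C@@H]2C)[C@H](O)[C@@H]1OC(=O)c1ccc(cc1)[N+](=O)[O-]
F7 | step 3 | (1R)-3-methylcyclohex-2-en-1-yl acetate | CC(=O)O[C@H]1C=C(C)CCC1
F8 | step 3 | trimethyl[(1-{[(1R)-3-methylcyclohex-2-en-1-yl]oxy}ethenyl)oxy]silane | C=C(O[Si](C)(C)C)O[C@H]1C=C(C)CCC1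
F9 | step 3 | trimethylsilyl [(1R)-1-methylcyclohex-2-en-1-yl]acetate | C[Si](C)(C)OC(=O)C[C@]1(C)C=CCCC1
F10 | step 3 | [(1R)-1-methylcyclohex-2-en-1-yl]acetic acid | OC(=O)C[C@]1(C)C=CCCC1
F11 | step 3 | [(1R)-1-methylcyclohex-2-en-1-yl]acetic pivalic anhydride | CC(C)(C)C(=O)OC(=O)C[C@]1(C)C=CCCC1
F12 | step 3 | (4R)-4-benzyl-3-{[(1R)-1-methylcyclohex-2-en-1-yl]acetyl}-1,3-oxazolidin-2-one | O=C(C[C@]1(C)C=CCCC1)N1[C@H](Cc2ccccc2)COC1=O
F13 | step 3 | (4R)-4-benzyl-3-{(2R)-2-[(1S)-1-methylcyclohex-2-en-1-yl]propanoyl}-1,3-oxazolidin-2-one | C[C@H]([C@]1(C)C=CCCC1)C(=O)N1[C@H](Cc2ccccc2)COC1=O
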